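The synthesis rests on cutting the trans-decalin at C5–C10 and C8–C9. The feature exploited is the ring A/ring B fusion itself: C5, quaternary C10 with its angular methyl C20, and C9, whose substituent C11 is cis to C20. This array maps onto an E C9=C10 enoyl dienophile and a C5–C8 dienol silyl ether, tied together by C1–C4. One intramolecular Diels–Alder reaction of the acyclic N-enoyl (S)-4-benzyloxazolidinone triene, which carries a C2 ethylene ketal and the C4 gem-dimethyl group, closes both rings and sets C5, C9 and C10. C13 is bought in and joined by Wittig olefination at C11. C2 is set last by α-face hydride delivery.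

Key step: step 12

Remark: labdane numbering (C1–C20) is used for every intermediate and α/β refer to the drawing in which C20 is β; the ketene acetal geometry of 8 is left open because both isomers should give 9.

Step 1
Reactants: 1 diethyl isopropylidenemalonate; 2 allylmagnesium bromide
Product: 3 diethyl 2-(2-methylpent-4-en-2-yl)malonate
Conditions: CuBr·SMe2 (10 mol %), THF, −40 → 0 °C; aq. work-up
Reagents that add atoms: none
Why: Copper-catalysed conjugate addition of a Grignard reagent to the doubly activated alkylidene malonate creates quaternary C4 with its two methyl groups and the C5–C7 allyl arm, a bond that a simple β,β-disubstituted enoate would not accept, and no stereocentre arises.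

Step 2
Reactants: 3 diethyl 2-(2-methylpent-4-en-2-yl)malonate
Product: 4 ethyl 3,3-dimethylhex-5-enoate
Conditions: LiCl, H2O, DMSO, 170 °C
Reagents that add atoms: none
Why: Krapcho dealkoxycarbonylation removes the surplus ester carbon, so that the remaining ester carbon is C2 and the former malonate CH becomes C3H2.

Step 3
Reactants: 4 ethyl 3,3-dimethylhex-5-enoate
Product: 5 3,3-dimethylhex-5-enal
Conditions: iBu2AlH (1.05 equiv), CH2Cl2, −78 °C; aq. potassium sodium tartrate
Reagents that add atoms: none
Why: Partial ester reduction with iBu2AlH stops at −78 °C at the aluminium hemiacetal, which collapses to the C2 aldehyde only on work-up.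

Step 4
Reactants: 6 methyl 3-methylbut-2-enoate
Product: 8 1-methoxy-3-methyl-1-(trimethylsilyloxy)buta-1,3-diene, via lithium dienolate 7 (not isolated)
Conditions: LiN(iPr)2, THF, −78 °C; then TMSCl, −78 °C → rt
Reagents that add atoms: chlorotrimethylsilane, C[Si](C)(C)Cl
Why: γ-Deprotonation of the senecioate and O-silylation of the extended enolate (silyl ketene acetal formation) give the vinylogous nucleophile whose terminal CH2 will become C1.

Step 5
Reactants: 5 3,3-dimethylhex-5-enal; 8 1-methoxy-3-methyl-1-(trimethylsilyloxy)buta-1,3-diene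
Product: 9 methyl (2E)-5-hydroxy-3,7,7-trimethyldeca-2,9-dienoate (racemic at C2)
Conditions: BF3·OEt2 (1.1 equiv), CH2Cl2/Et2O, −78 °C; aq. NaHCO3
Reagents that add atoms: none
Why: Vinylogous Mukaiyama aldol reaction in which the BF3-bound aldehyde is attacked in an open transition state by the unhindered terminal CH2 (C1) of the silyl dienolate, the extended s-trans diene delivering the E C9=C10 enoate (any Z isomer would lactonise and be removed on silica), and the C2 carbinol centre is formed as a racemate because it is erased in step 6.

Step 6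
Reactants: 9 methyl (2E)-5-hydroxy-3,7,7-trimethyldeca-2,9-dienoate
Product: 10 methyl (2E)-3,7,7-trimethyl-5-oxodeca-2,9-dienoate
Conditions: Dess–Martin periodinane, NaHCO3, CH2Cl2, 0 °C
Reagents that add atoms: none
Why: Dess–Martin oxidation under bicarbonate buffer is fast and essentially neutral, so the C2 ketone should form without enolisation towards C1, which would move or scramble the C9=C10 double bond.

Step 7
Reactants: 10 methyl (2E)-3,7,7-trimethyl-5-oxodeca-2,9-dienoate
Product: 11 methyl (2E)-4-[2-(2,2-dimethylpent-4-en-1-yl)-1,3-dioxolan-2-yl]-3-methylbut-2-enoate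
Conditions: (TMSOCH2)2 (2 equiv), TMSOTf (5 mol %), CH2Cl2, −78 → −20 °C; pyridine quench
Reagents that add atoms: 1,2-bis(trimethylsilyloxy)ethane, C[Si](C)(C)OCCO[Si](C)(C)C
Why: Noyori ketalisation, a TMSOTf-catalysed silyl transfer under aprotic conditions at low temperature, forms the dioxolane irreversibly without water or protic acid, conditions known to leave the position and geometry of nearby double bonds untouched.

Step 8
Reactants: 11 methyl (2E)-4-[2-(2,2-dimethylpent-4-en-1-yl)-1,3-dioxolan-2-yl]-3-methylbut-2-enoate
Product: 12 (2E)-4-[2-(2,2-dimethylpent-4-en-1-yl)-1,3-dioxolan-2-yl]-3-methylbut-2-enoic acid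
Conditions: LiOH, THF/MeOH/H2O, 40 °C; cold 1 M HCl to pH 4
Reagents that add atoms: lithium hydroxide, [Li+].[OH-]
Why: Saponification of the methyl ester, the ketal being inert to base and the carboxylate too electron-rich for deprotonation at C1, followed by a brief cold acidification that the dioxolane tolerates.

Step 9
Reactants: 12 (2E)-4-[2-(2,2-dimethylpent-4-en-1-yl)-1,3-dioxolan-2-yl]-3-methylbut-2-enoic acid; 13 (S)-4-benzyl-2-oxazolidinone
Product: 15 (4S)-4-benzyl-3-{(2E)-4-[2-(2,2-dimethylpent-4-en-1-yl)-1,3-dioxolan-2-yl]-3-methylbut-2-enoyl}oxazolidin-2-one, via mixed pivalic anhydride 14 (not isolated)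
Conditions: PivCl, Et3N, THF, −20 °C; then 13, LiCl, −20 °C → rt
Reagents that add atoms: pivaloyl chloride, CC(C)(C)C(=O)Cl (its atoms stay in 14 only)
Why: N-Acylation of the oxazolidinone through the mixed pivalic anhydride with LiCl and Et3N avoids strong base, the nucleophile attacking the enoyl carbonyl because the pivaloyl carbonyl is shielded by its tert-butyl group, and the stereocentre of the auxiliary comes unchanged from 13.

Step 10
Reactants: 15 terminal-alkene imide; 16 (E)-crotonaldehyde
Product: 17 (4S)-4-benzyl-3-{(2E)-4-[2-((4E)-2,2-dimethyl-6-oxohex-4-en-1-yl)-1,3-dioxolan-2-yl]-3-methylbut-2-enoyl}oxazolidin-2-one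
Conditions: 16 (5 equiv), second-generation Hoveyda–Grubbs catalyst (3 mol %), CH2Cl2, 40 °C
Reagents that add atoms: none
Why: Olefin cross-metathesis between the unhindered terminal alkene and the electron-poor partner crotonaldehyde gives the thermodynamically preferred E enal (C6=C7 with C8 as aldehyde), while the trisubstituted, electron-poor C9=C10 bond is inert to the ruthenium carbene.

Step 11
Reactants: 17 enal imide
Product: 18 N-enoyl (S)-4-benzyloxazolidinone triene with E C9=C10 enoyl group; C2 ethylene ketal; (5E,7E)-8-(tert-butyldimethylsilyloxy)diene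
Conditions: TBSOTf (1.2 equiv), Et3N (2.5 equiv), Et2O, −78 → 0 °C; filtration through Et3N-deactivated silica
Reagents that add atoms: tert-butyldimethylsilyl triflate, CC(C)(C)[Si](C)(C)OS(=O)(=O)C(F)(F)F
Why: Soft enolisation with O-silylation (dienol silyl ether formation) in which TBSOTf binds the aldehyde oxygen, the most Lewis-basic site, and Et3N removes a C5 proton, the s-trans enal giving the E C7=C8 enol ether and the bulk of C4 enforcing the E C5=C6 bond.

Step 12
Reactants: 18 silyloxydiene imide
Product: 19 trans-fused 6-ene cycloadduct (H-5α; 10β-CH3; H-9α with C11 imide β; 8β-OTBS; C2 ethylene ketal)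
Conditions: Me2AlCl (2.2 equiv), CH2Cl2 (0.01 M), −78 → −20 °C; then Et3N, aq. potassium sodium tartrate
Reagents that add atoms: none
Why: Two equivalents of Me2AlCl should turn the imide into the cationic O,O-chelate [imide·AlMe2]+ Me2AlCl2− with the enoyl group held s-cis, and its lowered LUMO then engages the electron-rich 1-silyloxydiene in a concerted, asynchronous, suprafacial [4+2] cycloaddition in which nucleophilic C5 bonds to electrophilic C10 ahead of C8–C9. The closest known reaction type is the dialkylaluminium-chloride-promoted intramolecular Diels–Alder reaction of N-enoyl oxazolidinone 1,7,9-decatrienes, stretched here to a β,β-disubstituted dienophile. Ring B closes as the new cyclohexene made of the six reacting carbons C5 to C10, and ring A closes as the six-membered tether ring (C1–C4 plus the new C5–C10 bond, type 1 mode with a chair-like tether). The benzyl group of the auxiliary covers the C9 re face of the chelate, so the diene adds to the C9 si/C10 re face and fixes the absolute configuration of C9 and C10, while the E alkene geometry is carried over suprafacially and places C11 cis to C20. The endo position of the chelated acyl group (tether exo) puts H-5 anti to C20 and so gives the trans fusion at C5, and the E geometry of C7=C8 places the silyl ether at C8 on the β face, cis to C11, a centre that is erased in step 20. The step needs endo and facial selectivity together with survival of ketal and dienol ether: the rigid chelate secures the first two, the tether fixes the regiochemistry, the C4 gem-dimethyl group and the C2 ketal populate the folded rotamer, and Me2AlCl destroys adventitious acid as methane so that only low-temperature Lewis acidity reaches the acid-labile groups.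

Step 13
Reactants: 19 cycloadduct
Product: 20 C11 primary alcohol (9β-CH2OH; 8β-OTBS; 6-ene; C2 ketal)
Conditions: LiBH4, MeOH (1 equiv), Et2O/THF, 0 °C → rt
Reagents that add atoms: none
Why: Reductive cleavage of an N-acyl oxazolidinone with LiBH4/MeOH, in which the small lithium-activated hydride reduces the exocyclic C11 carbonyl to the primary alcohol and releases the auxiliary, leaving ketal, silyl ether, alkene and all stereocentres untouched.

Step 14
Reactants: 20 C11 alcohol
Product: 21 C11 aldehyde (9β-CHO; 8β-OTBS; 6-ene; C2 ketal)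
Conditions: Dess–Martin periodinane, NaHCO3, CH2Cl2, 0 °C → rt; used after short filtration
Reagents that add atoms: none
Why: Dess–Martin oxidation gives the aldehyde under neutral conditions, which matters because C9–H is α to the new carbonyl and anti to the C8 silyloxy group, and the equatorial C9 configuration is in any case the stable one.

Step 15
Reactants: 22 methyl hydrogen (R)-3-methylglutarate
Product: 23 methyl (S)-4-iodo-3-methylbutanoate
Conditions: PhI(OAc)2, I2, cyclohexane, tungsten lamp, reflux
Reagents that add atoms: iodine, [I][I]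
Why: Hunsdiecker-type radical iododecarboxylation in the Suárez variant excises the free carboxyl carbon so that the remaining four-carbon chain is exactly C12–C15, and C13, which is not the radical centre, keeps the configuration bought with 22 (the descriptor changes from R to S only through the priority of iodine).

Step 16
Reactants: 23 methyl (S)-4-iodo-3-methylbutanoate
Product: 24 [(2S)-4-methoxy-2-methyl-4-oxobutyl]triphenylphosphonium iodide
Conditions: PPh3, MeCN, reflux
Reagents that add atoms: triphenylphosphine, c1ccccc1P(c1ccccc1)c1ccccc1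
Why: SN2 quaternisation of PPh3 by the primary iodide gives the Wittig salt without involving C13.

Step 17
Reactants: 21 C11 aldehyde; 24 phosphonium iodide
Product: 26 (11Z)-6,11-diene methyl ester (8β-OTBS; C2 ketal; C13 methyl as in the target), via phosphorus ylide 25 (not isolated)
Conditions: 24 (1.5 equiv), NaN(SiMe3)2 (1.4 equiv), THF, −78 → 0 °C; then 21, −78 °C → rt
Reagents that add atoms: none
Why: Wittig olefination in which the phosphonium α-proton is far more acidic than the ester α-protons, so that NaN(SiMe3)2 gives the non-stabilised ylide selectively, and this adds to the aldehyde at low temperature to form the C11=C12 bond (mainly Z, geometry irrelevant) with C9 and C13 unchanged.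

Step 18
Reactants: 26 diene ester
Product: 27 saturated 8β-silyl ether methyl ester (C2 ketal; 13R)
Conditions: H2 (1–4 atm), Pt/C (5 %), EtOAc, rt
Reagents that add atoms: none
Why: Heterogeneous catalytic hydrogenation saturates both disubstituted alkenes (C6=C7 and C11=C12) in one operation, platinum being chosen because it causes little double-bond migration (which could erode C9 or C13) and little allylic C–O hydrogenolysis, and no stereocentre is created.

Step 19
Reactants: 27 silyl ether ester
Product: 28 8β-alcohol methyl ester (C2 ketal)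
Conditions: Bu4NF, THF, rt → 45 °C
Reagents that add atoms: none
Why: Fluoride-driven desilylation, paid for by the strong Si–F bond, frees the axial C8 alcohol while ketal and ester stay in place.

Step 20
Reactants: 28 8β-alcohol
Product: 29 8-oxo methyl ester (C2 ketal)
Conditions: Dess–Martin periodinane, NaHCO3, CH2Cl2, rt
Reagents that add atoms: none
Why: Dess–Martin oxidation removes the sacrificial C8 stereocentre and gives the ketone, whose neighbour C9 already holds its side chain in the equatorial, thermodynamically preferred position.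

Step 21
Reactants: 29 8-oxo ester
Product: 30 methyl 2,2-ethylenedioxylabd-8(17)-en-15-oate
Conditions: Ph3PCH3Br (3.0 equiv), KOtBu (2.8 equiv), THF, 0 → 40 °C
Reagents that add atoms: methyltriphenylphosphonium bromide, C[P+](c1ccccc1)(c1ccccc1)c1ccccc1.[Br-]
Why: Wittig methylenation in which the ketone is much more electrophilic than the methyl ester towards Ph3P=CH2, a slight excess of salt over base keeps free alkoxide away from the ester, and reversible enolisation cannot invert the equatorial C9 substituent.

Step 22
Reactants: 30 ketal ester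
Product: 31 methyl 2-oxolabd-8(17)-en-15-oate
Conditions: PPTS (20 mol %), acetone/H2O, 50 °C
Reagents that add atoms: water, O
Why: Acid-catalysed ketal hydrolysis with a weak pyridinium acid, in which release of the syn-axial strain between the axial ketal oxygen and the C19 and C20 methyl groups speeds the cleavage, whereas the acid is too weak to protonate the 8(17)-alkene and move it into the ring.

Step 23
Reactants: 31 2-oxo ester
Product: 33 2β-hydroxylabd-8(17)-en-15-oic acid, via 2β-hydroxy ester 32 (not isolated)
Conditions: NaBH4, MeOH, 0 °C; then aq. LiOH, THF, 40 °C; cold 1 M HCl to pH 3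
Reagents that add atoms: lithium hydroxide, [Li+].[OH-]
Why: Borohydride reduction followed by saponification in the same flask, where the β face of the C2 carbonyl is closed by the two axial methyl groups C19 and C20, so that hydride arrives from the α face and gives the axial 2β-alcohol (2R), after which LiOH cleaves the unhindered methyl ester.

Step 24
Reactants: 33 2β-hydroxy acid
Product: 35 2β-acetoxylabd-8(17)-en-15-oic acid (target), via C15 mixed acetic anhydride 34 (not isolated)
Conditions: Ac2O, pyridine, DMAP (cat.), 40 °C; then H2O/THF, rt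
Reagents that add atoms: acetic anhydride, CC(=O)OC(C)=O
Why: DMAP-catalysed acetylation esterifies the hindered axial 2β-hydroxyl with retention at C2, and the mixed anhydride formed at C15 is hydrolysed selectively in the aqueous work-up because an anhydride is far more reactive than the secondary acetate.

Compound list

1 | diethyl isopropylidenemalonate | CCOC(=O)C(=C(C)C)C(=O)OCC | starting material
2 | allylmagnesium bromide | C=CC[Mg]Br | starting material
3 | diethyl 2-(2-methylpent-4-en-2-yl)malonate | C=CCC(C)(C)C(C(=O)OCC)C(=O)OCC | intermediate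
4 | ethyl 3,3-dimethylhex-5-enoate | C=CCC(C)(C)CC(=O)OCC | intermediate
5 | 3,3-dimethylhex-5-enal | C=CCC(C)(C)CC=O | intermediate
6 | methyl 3-methylbut-2-enoate | COC(=O)C=C(C)C | starting material
7 | lithium dienolate of 6 (not isolated) | C=C(C)C=C(OC)[O-].[Li+] | intermediate
8 | 1-methoxy-3-methyl-1-(trimethylsilyloxy)buta-1,3-diene | C=C(C)C=C(OC)O[Si](C)(C)C | intermediate
9 | methyl (2E)-5-hydroxy-3,7,7-trimethyldeca-2,9-dienoate, racemic at C2 | C=CCC(C)(C)CC(O)C/C(C)=C/C(=O)OC | intermediate
10 | methyl (2E)-3,7,7-trimethyl-5-oxodeca-2,9-dienoate | C=CCC(C)(C)CC(=O)C/C(C)=C/C(=O)OC | intermediate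
11 | methyl (2E)-4-[2-(2,2-dimethylpent-4-en-1-yl)-1,3-dioxolan-2-yl]-3-methylbut-2-enoate | C=CCC(C)(C)CC1(OCCO1)C/C(C)=C/C(=O)OC | intermediate
12 | (2E)-4-[2-(2,2-dimethylpent-4-en-1-yl)-1,3-dioxolan-2-yl]-3-methylbut-2-enoic acid | C=CCC(C)(C)CC1(OCCO1)C/C(C)=C/C(=O)O | intermediate
13 | (S)-4-benzyl-2-oxazolidinone | O=C1N[C@@H](Cc2ccccc2)CO1 | starting material
14 | mixed pivalic anhydride of 12 (not isolated) | C=CCC(C)(C)CC1(OCCO1)C/C(C)=C/C(=O)OC(=O)C(C)(C)C | intermediate
15 | N-enoyl (S)-4-benzyloxazolidinone with terminal alkene and C2 ketal | C=CCC(C)(C)CC1(OCCO1)C/C(C)=C/C(=O)N2[C@@H](Cc3ccccc3)COC2=O | intermediate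
16 | (E)-crotonaldehyde | C/C=C/C=O | starting material
17 | N-enoyl (S)-4-benzyloxazolidinone with (6E)-enal (C8 aldehyde) and C2 ketal | O=C/C=C/CC(C)(C)CC1(OCCO1)C/C(C)=C/C(=O)N2[C@@H](Cc3ccccc3)COC2=O | intermediate
18 | Diels–Alder precursor: E C9=C10 enoyl imide, C2 ethylene ketal, (5E,7E)-8-silyloxydiene | O=C(/C=C(\C)CC1(OCCO1)CC(C)(C)/C=C/C=C/O[Si](C)(C)C(C)(C)C)N2[C@@H](Cc3ccccc3)COC2=O | intermediate
19 | Diels–Alder adduct: trans-fused 6-ene, H-5α, 10β-CH3, H-9α, C11 imide β, 8β-OTBS, C2 ketal | CC(C)(C)[Si](C)(C)O[C@H]1C=C[C@H]2C(C)(C)CC3(OCCO3)C[C@]2(C)[C@H]1C(=O)N4[C@@H](Cc5ccccc5)COC4=O | intermediate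
20 | C11 alcohol (9β-CH2OH, 8β-OTBS, 6-ene, C2 ketal) | CC(C)(C)[Si](C)(C)O[C@H]1C=C[C@H]2C(C)(C)CC3(OCCO3)C[C@]2(C)[C@H]1CO | intermediate
21 | C11 aldehyde (9β-CHO, 8β-OTBS, 6-ene, C2 ketal) | CC(C)(C)[Si](C)(C)O[C@H]1C=C[C@H]2C(C)(C)CC3(OCCO3)C[C@]2(C)[C@H]1C=O | intermediate
22 | methyl hydrogen (R)-3-methylglutarate | OC(=O)C[C@@H](C)CC(=O)OC | starting material
23 | methyl (S)-4-iodo-3-methylbutanoate | IC[C@@H](C)CC(=O)OC | intermediate
24 | [(2S)-4-methoxy-2-methyl-4-oxobutyl]triphenylphosphonium iodide | c1ccccc1[P+](c1ccccc1)(c1ccccc1)C[C@@H](C)CC(=O)OC.[I-] | intermediate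
25 | ylide of 24 (not isolated) | c1ccccc1P(c1ccccc1)(c1ccccc1)=C[C@@H](C)CC(=O)OC | intermediate
26 | (11Z)-6,11-diene methyl ester, 8β-OTBS, C2 ketal | CC(C)(C)[Si](C)(C)O[C@H]1C=C[C@H]2C(C)(C)CC3(OCCO3)C[C@]2(C)[C@H]1/C=C\[C@@H](C)CC(=O)OC | intermediate
27 | saturated methyl ester, 8β-OTBS, C2 ketal, 13R | CC(C)(C)[Si](C)(C)O[C@H]1CC[C@H]2C(C)(C)CC3(OCCO3)C[C@]2(C)[C@H]1CC[C@@H](C)CC(=O)OC | intermediate
28 | 8β-hydroxy methyl ester, C2 ketal | O[C@H]1CC[C@H]2C(C)(C)CC3(OCCO3)C[C@]2(C)[C@H]1CC[C@@H](C)CC(=O)OC | intermediate
29 | 8-oxo methyl ester, C2 ketal | O=C1CC[C@H]2C(C)(C)CC3(OCCO3)C[C@]2(C)[C@H]1CC[C@@H](C)CC(=O)OC | intermediate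
30 | methyl 2,2-ethylenedioxylabd-8(17)-en-15-oate | C=C1CC[C@H]2C(C)(C)CC3(OCCO3)C[C@]2(C)[C@H]1CC[C@@H](C)CC(=O)OC | intermediate
31 | methyl 2-oxolabd-8(17)-en-15-oate | C=C1CC[C@H]2C(C)(C)CC(=O)C[C@]2(C)[C@H]1CC[C@@H](C)CC(=O)OC | intermediate
32 | methyl 2β-hydroxylabd-8(17)-en-15-oate (not isolated) | C=C1CC[C@H]2C(C)(C)C[C@@H](O)C[C@]2(C)[C@H]1CC[C@@H](C)CC(=O)OC | intermediate
33 | 2β-hydroxylabd-8(17)-en-15-oic acid | C=C1CC[C@H]2C(C)(C)C[C@@H](O)C[C@]2(C)[C@H]1CC[C@@H](C)CC(=O)O | intermediate
34 | 2β-acetoxy C15 mixed acetic anhydride (not isolated) | C=C1CC[C@H]2C(C)(C)C[C@@H](OC(C)=O)C[C@]2(C)[C@H]1CC[C@@H](C)CC(=O)OC(C)=O | intermediate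
35 | (2R,5S,9S,10S,13R)-2-acetoxylabd-8(17)-en-15-oic acid, CNP0205865.1 | C=C1CC[C@H]2C(C)(C)C[C@@H](OC(C)=O)C[C@]2(C)[C@H]1CC[C@@H](C)CC(=O)O | target

Total step count: 24. Longest linear sequence: 21 steps (steps 1–3, 5–14, 17–24).

Steps most likely to fail

**1. Step 12.** The β,β-disubstituted dienophile may react so slowly that opening of the dioxolane or loss of the silyl group under the stoichiometric aluminium Lewis acid overtakes the cycloaddition. Warming would erode endo and facial selectivity.
- The fallback replaces auxiliary control by catalyst control. It sets out from acid 12 and comes back to the route at alcohol 20.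
- Acid 12 is activated as 14 and coupled with achiral 2-oxazolidinone (LiCl, Et3N) to the achiral N-enoyl oxazolidinone F1.
- Cross-metathesis with 16 gives the achiral enal imide F2, and TBSOTf/Et3N gives the achiral silyloxydiene imide F3.
- A catalytic amount of the dicationic complex made from CuCl2, AgSbF6 and 2,2'-isopropylidenebis[(4R)-4-tert-butyl-2-oxazoline] then promotes the enantioselective intramolecular Diels–Alder reaction to the achiral-imide cycloadduct F4. This is a square-planar chelate of divalent copper with no chloride or alkyl group to transfer.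
- In the square-planar chelate the (R,R)-ligand shields the C9 re face as the benzyl group would.
- LiBH4/MeOH cleaves F4 to 20.

**2. Step 17.** Addition of the β-branched ylide to the crowded C11 aldehyde may be slow enough for the basic ylide to deprotonate C9. That would trigger β-elimination of the anti-periplanar, allylic silyloxy group at C8.
- The fallback avoids both the aldehyde and the base by making C11–C12 through an alkyl–alkyl Negishi coupling. It sets out from alcohol 20 (together with iodide 23) and comes back at 27.
- Alcohol 20 is converted with I2, PPh3 and imidazole into the C11 iodide F5.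
- Iodide 23 is treated with zinc dust and LiCl in THF to give the alkylzinc iodide F6.
- Ni(cod)2 with s-Bu-Pybox in DMA couples F5 and F6 to the 6-ene ester with saturated side chain F7. The zerovalent nickel precatalyst activates the alkyl iodide by a radical-type path that is little affected by β-branching.
- Hydrogenation as in step 18 gives 27.

**3. Step 13.** Hydride may attack the more accessible ring carbonyl of the auxiliary (endocyclic opening) instead of the C11 carbonyl, which is shielded by C10 and the C8 silyl ether.
- The fallback exchanges reduction for acyl substitution by a small, soft nucleophile. It sets out from 19 and comes back at aldehyde 21, bypassing 20.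
- LiSEt (EtSH, n-BuLi, THF, 0 °C) displaces the auxiliary selectively at the exocyclic carbonyl to give the S-ethyl thioester F8.
- iBu2AlH in CH2Cl2 at −78 °C reduces F8 directly to 21.

Further compounds

F1 | step 12 | 3-{(2E)-4-[2-(2,2-dimethylpent-4-en-1-yl)-1,3-dioxolan-2-yl]-3-methylbut-2-enoyl}oxazolidin-2-one | C=CCC(C)(C)CC1(OCCO1)C/C(C)=C/C(=O)N2CCOC2=O
F2 | step 12 | achiral enal imide (C8 aldehyde, 6E) | O=C/C=C/CC(C)(C)CC1(OCCO1)C/C(C)=C/C(=O)N2CCOC2=O
F3 | step 12 | achiral silyloxydiene imide (5E,7E; E C9=C10) | O=C(/C=C(\C)CC1(OCCO1)CC(C)(C)/C=C/C=C/O[Si](C)(C)C(C)(C)C)N2CCOC2=O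
F4 | step 12 | achiral-imide cycloadduct (ring stereocentres as in 19) | CC(C)(C)[Si](C)(C)O[C@H]1C=C[C@H]2C(C)(C)CC3(OCCO3)C[C@]2(C)[C@H]1C(=O)N4CCOC4=O
F5 | step 17 | C11 iodide (9β-CH2I, 8β-OTBS, 6-ene, C2 ketal) | CC(C)(C)[Si](C)(C)O[C@H]1C=C[C@H]2C(C)(C)CC3(OCCO3)C[C@]2(C)[C@H]1CI
F6 | step 17 | [(2S)-4-methoxy-2-methyl-4-oxobutyl]zinc iodide | I[Zn]C[C@@H](C)CC(=O)OC
F7 | step 17 | 6-ene methyl ester with saturated side chain, 8β-OTBS, C2 ketal | CC(C)(C)[Si](C)(C)O[C@H]1C=C[C@H]2C(C)(C)CC3(OCCO3)C[C@]2(C)[C@H]1CC[C@@H](C)CC(=O)OC
F8 | step 13 | S-ethyl C11 thioester (8β-OTBS, 6-ene, C2 ketal) | CC(C)(C)[Si](C)(C)O[C@H]1C=C[C@H]2C(C)(C)CC3(OCCO3)C[C@]2(C)[C@H]1C(=O)SCC
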